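**Strategy.** Atoms: C1 ester carbinol, C2 CH2, C3 C–Me, C4 =CH, C5 C=O, C6 quaternary C–Me, C7/C8 CH2, C9 isopropyl carbinol, C10 fusion CH. The route rests on cutting C6–C10 and C2–C3 of the cis-fused five–seven bicycle. Read backwards, C2, C1 and C10 form a 2-oxyallyl cation and C3–C6 an oxygenated diene (oxygen on C5) hung on C9 through C7–C8; their intramolecular (4+3) union closes both rings at once, fixes C6 and C10 under the influence of C9, and delivers a C4=C5 silyl enol ether that later becomes the C3=C4 enone. The precursor is an open-chain chloromethyl ketone with a (Z,E)-2-silyloxydiene, made from ozonised (S)-terpinen-4-ol.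

Key step: step 11

Assumption: (S)-(+)-terpinen-4-ol is bought in high enantiomeric purity; its carbinol carbon is carried unchanged into C9, so the optical purity of the target equals that of this material.

Convention: the locants C1–C10 defined above are used for every intermediate; β is the face of C10–H and the C6 methyl group in the bicycle, α the opposite face.

Design note: the chloromethyl ketone is unveiled last, from a Weinreb amide, so that the acid-labile dienol ether never meets acid or diazo chemistry; a hindered amine is used in the key step because the chloride is primary.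

**Step 1**
Reactants: 1 (S)-terpinen-4-ol
Product: 2 triethyl{[(1S)-4-methyl-1-(propan-2-yl)cyclohex-3-en-1-yl]oxy}silane
Conditions: TESOTf, 2,6-lutidine, CH2Cl2, 0 °C → rt
Reagents that add atoms: triethylsilyl trifluoromethanesulfonate, CC[Si](CC)(CC)OS(=O)(=O)C(F)(F)F
Why: Silyl triflate silylation with 2,6-lutidine protects the hindered tertiary alcohol without touching the stereocentre that later becomes C9, and this silyl ether is chosen because it should tolerate every step up to the final fluoride cleavage.

**Step 2**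
Reactants: 2 triethyl{[(1S)-4-methyl-1-(propan-2-yl)cyclohex-3-en-1-yl]oxy}silane
Product: 4 (3S)-6-oxo-3-(propan-2-yl)-3-[(triethylsilyl)oxy]heptanal, via secondary ozonide 3 (not isolated)
Conditions: O3, CH2Cl2, −78 °C; then PPh3, −78 °C → rt
Reagents that add atoms: ozone, [O-][O+]=O
Why: Ozonolysis (Criegee mechanism) with reductive work-up cleaves the only alkene and opens the ring to a methyl ketone (future C6 with its methyl group) and an aldehyde (future C1), the C9 centre being untouched.

**Step 3**
Reactants: 4 (3S)-6-oxo-3-(propan-2-yl)-3-[(triethylsilyl)oxy]heptanal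
Product: 5 (3S)-6-oxo-3-(propan-2-yl)-3-[(triethylsilyl)oxy]heptanoic acid
Conditions: NaClO2, NaH2PO4, 2-methyl-2-butene, t-BuOH/H2O, 0 °C → rt
Reagents that add atoms: sodium chlorite NaClO2, [Na+].[O-]Cl=O
Why: Pinnick oxidation converts only the aldehyde into the acid, leaves the methyl ketone alone and is buffered mildly enough for the tertiary silyl ether.

**Step 4**
Reactants: 5 (3S)-6-oxo-3-(propan-2-yl)-3-[(triethylsilyl)oxy]heptanoic acid; 6 N,O-dimethylhydroxylamine hydrochloride
Product: 8 (3S)-N-methoxy-N-methyl-6-oxo-3-(propan-2-yl)-3-[(triethylsilyl)oxy]heptanamide, via acyl imidazole 7 (not isolated)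
Conditions: 1,1'-carbonyldiimidazole, CH2Cl2, rt; then 6, rt
Reagents that add atoms: N,O-dimethylhydroxylamine hydrochloride (6), CNOC.Cl
Why: Activation as the acyl imidazole and aminolysis gives the Weinreb amide under neutral conditions, which parks C1 as an acyl group that survives the ylide, the Grignard reagent and the enol silylation and can be turned into the chloromethyl ketone at the very end without acid.

**Step 5**
Reactants: 8 (3S)-N-methoxy-N-methyl-6-oxo-3-(propan-2-yl)-3-[(triethylsilyl)oxy]heptanamide; 9 (methoxymethyl)triphenylphosphonium chloride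
Product: 10 (3S)-N,7-dimethoxy-N,6-dimethyl-3-(propan-2-yl)-3-[(triethylsilyl)oxy]hept-6-enamide (E/Z mixture)
Conditions: 9, KN(SiMe3)2, THF, 0 °C; then 8, −78 °C → rt
Reagents that add atoms: (methoxymethyl)triphenylphosphonium chloride (9), COC[P+](c1ccccc1)(c1ccccc1)c1ccccc1.[Cl-]
Why: Wittig methoxymethylenation of the methyl ketone adds the carbon that becomes C5, the ketone being far more electrophilic than the Weinreb amide and the enol ether geometry being of no consequence.

**Step 6**
Reactants: 10 (3S)-N,7-dimethoxy-N,6-dimethyl-3-(propan-2-yl)-3-[(triethylsilyl)oxy]hept-6-enamide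
Product: 11 (3S)-N-methoxy-N,6-dimethyl-7-oxo-3-(propan-2-yl)-3-[(triethylsilyl)oxy]heptanamide (both C6 epimers)
Conditions: TsOH·H2O (cat.), acetone/H2O, 0 °C → rt
Reagents that add atoms: water, O
Why: Acid-catalysed enol ether hydrolysis (C-protonation, hemiacetal collapse) unmasks the α-methyl aldehyde while the hindered tertiary silyl ether should outlast the brief, dilute acid; the C6 centre formed here is not controlled and need not be, since C6 becomes sp2 in step 9.

**Step 7**
Reactants: 11 (3S)-N-methoxy-N,6-dimethyl-7-oxo-3-(propan-2-yl)-3-[(triethylsilyl)oxy]heptanamide; 12 (E)-1-bromopropene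
Product: 13 (3S,8E)-7-hydroxy-N-methoxy-N,6-dimethyl-3-(propan-2-yl)-3-[(triethylsilyl)oxy]dec-8-enamide (diastereomer mixture at chain C6 and C7)
Conditions: 12, t-BuLi (2 equiv), Et2O, −78 °C; MgBr2·OEt2; then 11, THF, −78 °C; aq. NH4Cl
Reagents that add atoms: (E)-1-bromopropene (12), C/C=C/Br
Why: Bromine–lithium exchange keeps the E geometry, and after transmetalation the alkenyl Grignard reagent adds to the aldehyde far faster than to the Weinreb amide (Grignard 1,2-addition); the carbinol centre is formed unselectively and is oxidised away in step 8.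

**Step 8**
Reactants: 13 (3S,8E)-7-hydroxy-N-methoxy-N,6-dimethyl-3-(propan-2-yl)-3-[(triethylsilyl)oxy]dec-8-enamide
Product: 14 (3S,8E)-N-methoxy-N,6-dimethyl-7-oxo-3-(propan-2-yl)-3-[(triethylsilyl)oxy]dec-8-enamide (both C6 epimers)
Conditions: Dess–Martin periodinane, CH2Cl2, 0 °C → rt
Reagents that add atoms: none
Why: Dess–Martin oxidation of the allylic alcohol gives the (E)-propenyl ketone under near-neutral conditions without moving the double bond or harming the silyl ether.

**Step 9**
Reactants: 14 (3S,8E)-N-methoxy-N,6-dimethyl-7-oxo-3-(propan-2-yl)-3-[(triethylsilyl)oxy]dec-8-enamide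
Product: 15 (3S,6Z,8E)-7-[(tert-butyldimethylsilyl)oxy]-N-methoxy-N,6-dimethyl-3-(propan-2-yl)-3-[(triethylsilyl)oxy]deca-6,8-dienamide
Conditions: TBSOTf, Et3N, CH2Cl2, −78 → 0 °C
Reagents that add atoms: tert-butyldimethylsilyl trifluoromethanesulfonate, CC(C)(C)[Si](C)(C)OS(=O)(=O)C(F)(F)F
Why: Soft enolisation (O-silylation of the ketone, then amine deprotonation at the α'-methine C6) should give the cross-conjugated 2-silyloxydiene with the longer chain syn to the silyloxy group (Z), while the Weinreb amide does not enolise under these conditions.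

**Step 10**
Reactants: 15 (3S,6Z,8E)-7-[(tert-butyldimethylsilyl)oxy]-N-methoxy-N,6-dimethyl-3-(propan-2-yl)-3-[(triethylsilyl)oxy]deca-6,8-dienamide; 16 chloroiodomethane
Product: 18 (4S,7Z,9E)-8-[(tert-butyldimethylsilyl)oxy]-1-chloro-7-methyl-4-(propan-2-yl)-4-[(triethylsilyl)oxy]undeca-7,9-dien-2-one, via lithium alkoxide adduct 17 (not isolated)
Conditions: 16, MeLi·LiBr, THF/Et2O, −78 °C; aq. NH4Cl
Reagents that add atoms: chloroiodomethane (16), ClCI
Why: Chloromethyllithium, generated by iodine–lithium exchange in the presence of the substrate, adds once to the Weinreb amide and the chelated tetrahedral adduct releases the chloromethyl ketone only on quench (Weinreb ketone synthesis with a lithium carbenoid), so the dienol ether is never exposed to acid.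

**Step 11**
Reactants: 18 (4S,7Z,9E)-8-[(tert-butyldimethylsilyl)oxy]-1-chloro-7-methyl-4-(propan-2-yl)-4-[(triethylsilyl)oxy]undeca-7,9-dien-2-one
Product: 20 cis-fused cycloadduct (3R,3aS,6R,8aS)-8-[(tert-butyldimethylsilyl)oxy]-6,8a-dimethyl-3-(propan-2-yl)-3-[(triethylsilyl)oxy]-2,3,3a,5,6,8a-hexahydroazulen-4(1H)-one, via oxyallyl cation 19 (not isolated)
Conditions: i-Pr2NEt, LiClO4 (3 M), Et2O, rt
Reagents that add atoms: none
Why: i-Pr2NEt, too hindered to alkylate the primary chloride, enolises 18 towards C10 and lithium-assisted loss of chloride gives oxyallyl cation 19 (C2–C1–C10); C6 of the silyloxydiene bonds to C10 and the enolate carbon C2 then bonds to C3 of the resulting silyloxyallyl cation, in one asynchronous event or in two fast steps, leaving the C4=C5 silyl enol ether. The closest known reaction type is the amine/LiClO4-mediated intramolecular (4+3) cycloaddition of α-chloro ketones that carry a tethered 1,3-diene, which gives five–seven fused ketones. The five-membered ring closes through the C7–C8–C9 tether by a 5-exo attack of the enol ether carbon C6 on C10, and the seven-membered ring closes across the diene termini when C2 bonds to the allyl-cation terminus C3. C6 and C10 are set together in the compact arrangement in which the oxyallyl oxygen lies over the diene, which puts C1 and C5 on one face of the new cyclopentane (cis fusion), while the C10 face is chosen by C9: its C–O bond is expected to lie in the cation plane next to C10–H and opposed to the oxyallyl dipole, the tether carbon C8 on the diene side and the isopropyl group on the far side, so that C1 ends up syn to isopropyl; C3 follows from suprafacial addition to the (Z,E)-diene and is erased in step 14. The step needs seven-ring closure at C3 to win over five-ring closure at C5 or loss of silicon from the open zwitterion, and it needs the right C10 face. The s-cis-capable (E)-propenyl unit, the slowly leaving TBS group, the aprotic medium and the bulky, poorly chelating silyl ether on C9 are the features meant to secure this.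

**Step 12**
Reactants: 20 cis-fused cycloadduct
Product: 21 (3R,3aR,4S,6R,8aS)-8-[(tert-butyldimethylsilyl)oxy]-6,8a-dimethyl-3-(propan-2-yl)-3-[(triethylsilyl)oxy]-1,2,3,3a,4,5,6,8a-octahydroazulen-4-ol
Conditions: LiBH(s-Bu)3, THF, −78 °C; aq. NH4Cl
Reagents that add atoms: none
Why: Hydride transfer from the bulky borohydride is expected on the convex face of the cis-fused bicycle, the face of C10–H and the C6 methyl group and away from the folded cyclopentane and its α-isopropyl group, which sets the C1 hydroxyl α (trans to C10–H) at a temperature too low for C10 epimerisation (diastereoselective ketone reduction).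

**Step 13**
Reactants: 21 C1 α-alcohol; 22 4-methoxybenzoyl chloride
Product: 23 (3R,3aR,4S,6R,8aS)-8-[(tert-butyldimethylsilyl)oxy]-6,8a-dimethyl-3-(propan-2-yl)-3-[(triethylsilyl)oxy]-1,2,3,3a,4,5,6,8a-octahydroazulen-4-yl 4-methoxybenzoate
Conditions: 22, Et3N, DMAP, CH2Cl2, rt → 40 °C
Reagents that add atoms: 4-methoxybenzoyl chloride (22), COc1ccc(C(=O)Cl)cc1
Why: DMAP-catalysed acylation of the secondary alcohol proceeds with retention at C1 under basic conditions that both silyl groups tolerate, and the trans relation of the C1 and C9 oxygens disfavours silyl migration.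

**Step 14**
Reactants: 23 C1 4-methoxybenzoate with C5 silyl enol ether
Product: 24 (3R,3aR,4S,8aS)-6,8a-dimethyl-8-oxo-3-(propan-2-yl)-3-[(triethylsilyl)oxy]-1,2,3,3a,4,5,8,8a-octahydroazulen-4-yl 4-methoxybenzoate
Conditions: Pd(OAc)2 (1.1 equiv), MeCN, rt → 40 °C
Reagents that add atoms: none
Why: Saegusa–Ito oxidation: divalent palladium takes the silyl enol ether to a C4-bound palladium enolate and syn β-hydride elimination of the C3 hydrogen gives the C3=C4 enone, the only regiochemistry open because C6 is quaternary, with loss of the C3 stereocentre.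

**Step 15**
Reactants: 24 enone ester with C9 triethylsilyl ether
Product: 25 (3R,3aR,4S,8aS)-3-hydroxy-6,8a-dimethyl-8-oxo-3-(propan-2-yl)-1,2,3,3a,4,5,8,8a-octahydroazulen-4-yl 4-methoxybenzoate (CNP0301380.1)
Conditions: HF·pyridine, pyridine, THF, 0 °C → rt
Reagents that add atoms: none
Why: Fluoride cleavage of the tertiary triethylsilyl ether in buffered HF·pyridine frees the C9 alcohol without base, which could otherwise trigger vinylogous elimination of the C1 ester from the enone.

**Compound list**

1 | (S)-terpinen-4-ol | CC1=CC[C@](O)(C(C)C)CC1 | starting material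
2 | triethyl{[(1S)-4-methyl-1-(propan-2-yl)cyclohex-3-en-1-yl]oxy}silane | CC1=CC[C@](O[Si](CC)(CC)CC)(C(C)C)CC1 | intermediate
3 | secondary ozonide of 2: 1-methyl-4-(propan-2-yl)-4-[(triethylsilyl)oxy]-7,8,9-trioxabicyclo[4.2.1]nonane, C4 as in 2, bridgeheads unassigned | CC12CC[C@@](O[Si](CC)(CC)CC)(C(C)C)CC(OO1)O2 | intermediate (not isolated)
4 | (3S)-6-oxo-3-(propan-2-yl)-3-[(triethylsilyl)oxy]heptanal | O=CC[C@](O[Si](CC)(CC)CC)(C(C)C)CCC(C)=O | intermediate
5 | (3S)-6-oxo-3-(propan-2-yl)-3-[(triethylsilyl)oxy]heptanoic acid | OC(=O)C[C@](O[Si](CC)(CC)CC)(C(C)C)CCC(C)=O | intermediate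
6 | N,O-dimethylhydroxylamine hydrochloride | CNOC.Cl | starting material
7 | acyl imidazole of 5: (3S)-1-(1H-imidazol-1-yl)-3-(propan-2-yl)-3-[(triethylsilyl)oxy]heptane-1,6-dione | O=C(C[C@](O[Si](CC)(CC)CC)(C(C)C)CCC(C)=O)n1ccnc1 | intermediate (not isolated)
8 | (3S)-N-methoxy-N-methyl-6-oxo-3-(propan-2-yl)-3-[(triethylsilyl)oxy]heptanamide | CON(C)C(=O)C[C@](O[Si](CC)(CC)CC)(C(C)C)CCC(C)=O | intermediate
9 | (methoxymethyl)triphenylphosphonium chloride | COC[P+](c1ccccc1)(c1ccccc1)c1ccccc1.[Cl-] | starting material
10 | (3S)-N,7-dimethoxy-N,6-dimethyl-3-(propan-2-yl)-3-[(triethylsilyl)oxy]hept-6-enamide, E/Z mixture | CON(C)C(=O)C[C@](O[Si](CC)(CC)CC)(C(C)C)CCC(C)=COC | intermediate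
11 | (3S)-N-methoxy-N,6-dimethyl-7-oxo-3-(propan-2-yl)-3-[(triethylsilyl)oxy]heptanamide, both C6 epimers | CON(C)C(=O)C[C@](O[Si](CC)(CC)CC)(C(C)C)CCC(C)C=O | intermediate
12 | (E)-1-bromopropene | C/C=C/Br | starting material
13 | (3S,8E)-7-hydroxy-N-methoxy-N,6-dimethyl-3-(propan-2-yl)-3-[(triethylsilyl)oxy]dec-8-enamide, mixture at chain C6 and C7 | CON(C)C(=O)C[C@](O[Si](CC)(CC)CC)(C(C)C)CCC(C)C(O)/C=C/C | intermediate
14 | (3S,8E)-N-methoxy-N,6-dimethyl-7-oxo-3-(propan-2-yl)-3-[(triethylsilyl)oxy]dec-8-enamide, both C6 epimers | CON(C)C(=O)C[C@](O[Si](CC)(CC)CC)(C(C)C)CCC(C)C(=O)/C=C/C | intermediate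
15 | (3S,6Z,8E)-7-[(tert-butyldimethylsilyl)oxy]-N-methoxy-N,6-dimethyl-3-(propan-2-yl)-3-[(triethylsilyl)oxy]deca-6,8-dienamide | CON(C)C(=O)C[C@](O[Si](CC)(CC)CC)(C(C)C)CC/C(C)=C(O[Si](C)(C)C(C)(C)C)/C=C/C | intermediate
16 | chloroiodomethane | ClCI | starting material
17 | lithium alkoxide adduct of 15 with chloromethyllithium (tetrahedral N-methoxy-N-methyl hemiaminal, new centre unassigned) | CON(C)C(O[Li])(CCl)C[C@](O[Si](CC)(CC)CC)(C(C)C)CC/C(C)=C(O[Si](C)(C)C(C)(C)C)/C=C/C | intermediate (not isolated)
18 | (4S,7Z,9E)-8-[(tert-butyldimethylsilyl)oxy]-1-chloro-7-methyl-4-(propan-2-yl)-4-[(triethylsilyl)oxy]undeca-7,9-dien-2-one (chloromethyl ketone with tethered 2-silyloxydiene) | ClCC(=O)C[C@](O[Si](CC)(CC)CC)(C(C)C)CC/C(C)=C(O[Si](C)(C)C(C)(C)C)/C=C/C | intermediate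
19 | oxyallyl cation (zwitterion) across C2–C1–C10 of 18, tether syn to the oxyallyl oxygen | [O-]/C([CH2+])=C\[C@](O[Si](CC)(CC)CC)(C(C)C)CC/C(C)=C(O[Si](C)(C)C(C)(C)C)/C=C/C | intermediate (not isolated)
20 | (3R,3aS,6R,8aS)-8-[(tert-butyldimethylsilyl)oxy]-6,8a-dimethyl-3-(propan-2-yl)-3-[(triethylsilyl)oxy]-2,3,3a,5,6,8a-hexahydroazulen-4(1H)-one; C1 ketone, C4=C5 silyl enol ether, C6–CH3, C10–H, C9–OSiEt3 and C3–H β, isopropyl and C3–CH3 α | O=C1C[C@@H](C)C=C(O[Si](C)(C)C(C)(C)C)[C@@]2(C)CC[C@@](O[Si](CC)(CC)CC)(C(C)C)[C@@H]12 | intermediate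
21 | (3R,3aR,4S,6R,8aS)-8-[(tert-butyldimethylsilyl)oxy]-6,8a-dimethyl-3-(propan-2-yl)-3-[(triethylsilyl)oxy]-1,2,3,3a,4,5,6,8a-octahydroazulen-4-ol; C1–OH α | O[C@H]1C[C@@H](C)C=C(O[Si](C)(C)C(C)(C)C)[C@@]2(C)CC[C@@](O[Si](CC)(CC)CC)(C(C)C)[C@@H]12 | intermediate
22 | 4-methoxybenzoyl chloride | COc1ccc(C(=O)Cl)cc1 | starting material
23 | (3R,3aR,4S,6R,8aS)-8-[(tert-butyldimethylsilyl)oxy]-6,8a-dimethyl-3-(propan-2-yl)-3-[(triethylsilyl)oxy]-1,2,3,3a,4,5,6,8a-octahydroazulen-4-yl 4-methoxybenzoate | COc1ccc(C(=O)O[C@H]2C[C@@H](C)C=C(O[Si](C)(C)C(C)(C)C)[C@@]3(C)CC[C@@](O[Si](CC)(CC)CC)(C(C)C)[C@@H]23)cc1 | intermediate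
24 | (3R,3aR,4S,8aS)-6,8a-dimethyl-8-oxo-3-(propan-2-yl)-3-[(triethylsilyl)oxy]-1,2,3,3a,4,5,8,8a-octahydroazulen-4-yl 4-methoxybenzoate | COc1ccc(C(=O)O[C@H]2CC(C)=CC(=O)[C@@]3(C)CC[C@@](O[Si](CC)(CC)CC)(C(C)C)[C@@H]23)cc1 | intermediate
25 | (3R,3aR,4S,8aS)-3-hydroxy-6,8a-dimethyl-8-oxo-3-(propan-2-yl)-1,2,3,3a,4,5,8,8a-octahydroazulen-4-yl 4-methoxybenzoate; C6–CH3, C10–H and C9–OH β, isopropyl and C1 ester oxygen α | COc1ccc(C(=O)O[C@H]2CC(C)=CC(=O)[C@@]3(C)CC[C@@](O)(C(C)C)[C@@H]23)cc1 | target

**Totals**

Total step count: 15. Longest linear sequence: 15 steps (1 → 25).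

**Steps most likely to fail**

Step 11 (key step). Ionisation may be slow because enolisation has to occur at the hindered C10 methylene. After the first bond the open zwitterion may lose silicon or close a five-membered ring at C5 instead of bonding at C3 (loss of periselectivity). The C10 face or the compact geometry may not be obeyed (poor facial selectivity). Fallback, making the two bonds one after the other with known reactions: 18 is ionised with i-Pr2NEt in CF3CH2OH, where the solvent is expected to strip the silyl group from the open cation once C6–C10 is formed, giving the cyclopentane diketone F1 (acetyl on C10, (E)-but-2-enoyl and methyl on C6). Kinetic deprotonation of the acetyl methyl group with LiN(i-Pr)2 (THF, −78 °C), warming so that the enolate closes the seven-membered ring by intramolecular Michael addition to C3, and O-silylation of the resulting C5 enolate with TBSOTf bring the material back to the route at 20. Should the Michael closure give the C3 epimer of 20 F2 instead, steps 12 and 13 carry it on as the C3-epimeric alcohol F3 and the C3-epimeric ester F4, and step 14 removes C3 as a stereocentre, so that this branch rejoins at 24.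

Step 12. Hydride may be delivered from the concave face (wrong C1 configuration), or the basic reagent may epimerise C10 before reduction. Fallback: if the reduction of 20 gives the C1-epimeric alcohol F5, it is esterified with inversion at C1 by a Mitsunobu reaction (4-methoxybenzoic acid, PPh3, diisopropyl azodicarboxylate, toluene, 0 °C → rt). This reaches 23 directly and replaces step 13; the face that accepted hydride is then also the face open to the carboxylate.

Step 9. Deprotonation may occur at the γ-methyl group of the propenyl ketone instead of at C6 (loss of regiocontrol), or the enol ether may form as a mixture of geometries. Fallback, in which the enolate is made by addition and not by deprotonation: aldehyde 11 is oxidised (NaClO2, NaH2PO4, 2-methyl-2-butene) to the carboxylic acid F6. The acid is converted under neutral conditions with 1-chloro-N,N,2-trimethylprop-1-en-1-amine into the acid chloride F7, which is dehydrochlorinated with Et3N in Et2O to the alkyl methyl ketene F8, the ammonium salt being filtered off. The filtrate is added at −78 °C to (E)-prop-1-enyllithium (from 12 and t-BuLi). Attack in the ketene plane from the side of the smaller methyl group should give the lithium enolate F9 with oxygen syn to the chain, and silylation with TBSOTf returns to the route at 15.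

**Further compounds**

F1 | step 11 | cyclopentane diketone: C6–C10 bonded monocycle with acetyl on C10, (E)-but-2-enoyl and methyl on C6, C9 silyl ether, configuration at C6, C9, C10 as in 20 | C/C=C/C(=O)[C@@]1(C)CC[C@@](O[Si](CC)(CC)CC)(C(C)C)[C@H]1C(C)=O
F2 | step 11 | C3 epimer of 20 | O=C1C[C@H](C)C=C(O[Si](C)(C)C(C)(C)C)[C@@]2(C)CC[C@@](O[Si](CC)(CC)CC)(C(C)C)[C@@H]12
F3 | step 11 | C3 epimer of 21 | O[C@H]1C[C@H](C)C=C(O[Si](C)(C)C(C)(C)C)[C@@]2(C)CC[C@@](O[Si](CC)(CC)CC)(C(C)C)[C@@H]12
F4 | step 11 | C3 epimer of 23 | COc1ccc(C(=O)O[C@H]2C[C@H](C)C=C(O[Si](C)(C)C(C)(C)C)[C@@]3(C)CC[C@@](O[Si](CC)(CC)CC)(C(C)C)[C@@H]23)cc1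
F5 | step 12 | C1 epimer of 21 (C1–OH β) | O[C@@H]1C[C@@H](C)C=C(O[Si](C)(C)C(C)(C)C)[C@@]2(C)CC[C@@](O[Si](CC)(CC)CC)(C(C)C)[C@@H]12
F6 | step 9 | (5S)-7-[methoxy(methyl)amino]-2-methyl-7-oxo-5-(propan-2-yl)-5-[(triethylsilyl)oxy]heptanoic acid, both C2 epimers | CON(C)C(=O)C[C@](O[Si](CC)(CC)CC)(C(C)C)CCC(C)C(=O)O
F7 | step 9 | acid chloride of F6 | CON(C)C(=O)C[C@](O[Si](CC)(CC)CC)(C(C)C)CCC(C)C(=O)Cl
F8 | step 9 | alkyl methyl ketene from F7 | CON(C)C(=O)C[C@](O[Si](CC)(CC)CC)(C(C)C)CCC(C)=C=O
F9 | step 9 | lithium (Z)-dienolate corresponding to 15 | CON(C)C(=O)C[C@](O[Si](CC)(CC)CC)(C(C)C)CC/C(C)=C(O[Li])/C=C/C
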